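The route rests on cutting the C4a–C8a bond of ring A. Ring A bears oxygen on C5, C7 and C8a, methoxy groups on C6 and C8 and the acyl carbon C4 on C4a. It is mirror-symmetric about the C4a–C7 axis and therefore maps onto a linear polyketo ester running from C8a to C3. A kojic-acid-derived 4-pyranone with a CH(OMe)CO2Me arm and a CH2OMe arm flanking the ring oxygen hides this chain. In one operation methoxide unzips the pyranone, remains as the C7 methoxy group, and the C4a carbanion acylates C8a, giving the aromatic ring A ketone. Allan–Robinson annulation with a benzyl-protected ring B anhydride and hydrogenolysis finish the flavone.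

Key step: step 3

Remark on the chemistry: the key step is run in dry methanol, where the nucleophile that opens the pyranone is methoxide, so the C7 oxygen of the ring A ketone emerges as OCH3 rather than OH; the bond formed, the ring closed and the skeleton are unaffected, a later 7-O-methylation becomes superfluous, and hydroxide, which would saponify the acyl-donor ester, is kept out; the target has no stereocentre and all chiral intermediates are racemic.

Step 1
Reactants: 1 kojic acid (5-hydroxy-2-(hydroxymethyl)-4H-pyran-4-one); 2 methyl glyoxylate (freshly distilled, 1.3 equiv)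
Product: 3 methyl 2-hydroxy-2-[3-hydroxy-6-(hydroxymethyl)-4-oxo-4H-pyran-2-yl]acetate (racemic)
Conditions: DABCO (0.2 equiv), 1,4-dioxane, rt
Reagents that add atoms: none
Why: Aldol-type hydroxyalkylation (the enol counterpart of the Lederer–Manasse reaction), in which the amine-generated enolate of the 5-hydroxy-4-pyranone reacts at C6, the free carbon ortho to the enolic oxygen, as known for kojic acid and allomaltol with aldehydes, while the ester group disfavours ionisation of the carbinol and hence a second condensation, and the new carbinol centre forms as a racemate that step 3 erases.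

Step 2
Reactants: 3 methyl 2-hydroxy-2-[3-hydroxy-6-(hydroxymethyl)-4-oxo-4H-pyran-2-yl]acetate
Product: 4 methyl 2-methoxy-2-[3-methoxy-6-(methoxymethyl)-4-oxo-4H-pyran-2-yl]acetate (racemic)
Conditions: MeI (12 equiv), Ag2O (4.5 equiv), 4 Å MS, DMF, rt, dark
Reagents that add atoms: iodomethane (MeI), CI
Why: Purdie–Irvine methylation in DMF, in which Ag2O activates MeI and takes up HI without generating a free alkoxide, so the acidic enol, the primary alcohol and the α-hydroxy ester should all be etherified while retro-aldol cleavage, ester hydrolysis and C-methylation at the acidic CH are avoided.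

Step 3
Reactants: 4 methyl 2-methoxy-2-[3-methoxy-6-(methoxymethyl)-4-oxo-4H-pyran-2-yl]acetate
Product: 7 1-(2,6-dihydroxy-3,4,5-trimethoxyphenyl)-2-methoxyethan-1-one, via ring-opened Z enol ether 5 (not isolated), via cyclohexenedione 6 (not isolated)
Conditions: Mg(OMe)2 (4 equiv), dry MeOH, reflux, Ar; then 1 M HCl, 0 °C
Reagents that add atoms: magnesium dimethoxide, Mg(OMe)2, [Mg+2].[O-]C.[O-]C
Why: Methoxide adds reversibly to the pyranone carbon bearing the ester arm (future C7), the ring oxygen departs by retro-oxa-Michael cleavage as the magnesium β-diketonate spanning C5–C4a–C4, and in the Z enol ether 5 the C4a carbanion attacks the ester carbon C8a, expels methoxide (C4a–C8a formed) and gives cyclohexenedione 6, which enolises to arene 7, so that 4 is in sum isomerised. The closest known reaction types are the base opening of 4-pyranones to 1,3,5-tricarbonyl chains and the Mg(OMe)2-mediated Claisen (Dieckmann-type) cyclisation of 3,5,7-triketo esters, free or masked as pyrones and O-methyl enol ethers, to acylphloroglucinols. Ring A closes in the 6-exo-trig mode on a magnesium template that binds the diketonate and the α-methoxy ester, and the E and Z forms of the push-pull alkene in 5 interconvert by methoxide addition and elimination. No stereocentre is formed, and the racemic CH(OMe) centre of 4 ends as the planar carbon C8. The step needs Claisen folding to win: aldol attack of C8 on C4 would leave C8 quaternary (OMe and CO2Me) and unable to aromatise, so it reverts; closure of the terminal carbon C3 onto C7 would require a second deprotonation of the diketonate that methoxide in methanol cannot effect; methoxide attack at the other oxygen-bound ring carbon (future C4) and lactonisation to a 2-pyranone are reversible dead ends, so only the chelated phenoxide of 7 should accumulate. Water is excluded because hydroxide would saponify the activated α-methoxy ester before the ring opens, whereas the methyl ester and methoxide pair makes transesterification degenerate.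

Step 4
Reactants: 8 3,5-dihydroxy-4-methoxybenzoic acid
Product: 10 3,5-bis(benzyloxy)-4-methoxybenzoic acid, via benzyl ester 9 (not isolated)
Conditions: BnBr (3.3 equiv), K2CO3 (4 equiv), DMF, 60 °C; filter, concentrate; then NaOH, MeOH–THF–H2O, 60 °C; then HCl
Reagents that add atoms: benzyl bromide (BnBr), BrCc1ccccc1; sodium hydroxide, NaOH, [Na+].[OH-]
Why: Williamson benzylation of both phenols and of the carboxylate followed by saponification of the crude benzyl ester, both routine for gallic acid derivatives, leaves the 4-methoxy group and the benzyl ethers untouched.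

Step 5
Reactants: 10 3,5-bis(benzyloxy)-4-methoxybenzoic acid (two molecules)
Product: 11 3,5-bis(benzyloxy)-4-methoxybenzoic anhydride
Conditions: DCC (0.5 equiv per acid), CH2Cl2, 0 °C to rt; filter
Reagents that add atoms: none
Why: Carbodiimide dehydration, in which DCC converts one acid molecule into the O-acylisourea that the second carboxylate attacks to give the symmetrical anhydride, while the insoluble urea is filtered off.

Step 6
Reactants: 7 1-(2,6-dihydroxy-3,4,5-trimethoxyphenyl)-2-methoxyethan-1-one; 11 3,5-bis(benzyloxy)-4-methoxybenzoic anhydride (4 equiv)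
Product: 13 2-[3,5-bis(benzyloxy)-4-methoxyphenyl]-5-hydroxy-3,6,7,8-tetramethoxy-4H-chromen-4-one, via 5-O-aroyl flavone 12 (not isolated)
Conditions: Et3N, 160 °C, sealed tube, Ar; then KOH, EtOH–H2O, reflux; then HCl
Reagents that add atoms: none
Why: Allan–Robinson flavone synthesis in its triethylamine variant, long used on ω-methoxy polyhydroxyacetophenones, builds ring C by O-aroylation, base-induced aroyl transfer to the CH2(OMe) carbon (future C3) and cyclodehydration, the two ortho hydroxyl groups of 7 being equivalent across the C4a–C7 axis so that only one flavone and no distinct Wessely–Moser isomer can arise, and the KOH treatment cleaves the surplus aryl ester on O5 without touching the ethers.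

Step 7
Reactants: 13 2-[3,5-bis(benzyloxy)-4-methoxyphenyl]-5-hydroxy-3,6,7,8-tetramethoxy-4H-chromen-4-one
Product: 14 5,3',5'-trihydroxy-3,6,7,8,4'-pentamethoxyflavone (target)
Conditions: H2 (1 atm), 10% Pd/C, EtOAc–MeOH, rt
Reagents that add atoms: none
Why: Catalytic hydrogenolysis of the two benzyl aryl ethers is selective because the tetrasubstituted C2=C3 bond of the vinylogous ester and the aryl methyl ethers are inert at one atmosphere, which should release the 3'- and 5'-hydroxyl groups and give the target.

Compound list
1 | kojic acid, 5-hydroxy-2-(hydroxymethyl)-4H-pyran-4-one | OCc1cc(=O)c(O)co1 | starting material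
2 | methyl glyoxylate, methyl 2-oxoacetate | COC(=O)C=O | starting material
3 | methyl 2-hydroxy-2-[3-hydroxy-6-(hydroxymethyl)-4-oxo-4H-pyran-2-yl]acetate, racemic | OCc1cc(=O)c(O)c(C(O)C(=O)OC)o1 | intermediate
4 | methyl 2-methoxy-2-[3-methoxy-6-(methoxymethyl)-4-oxo-4H-pyran-2-yl]acetate, racemic | COCc1cc(=O)c(OC)c(C(OC)C(=O)OC)o1 | intermediate
5 | methyl (3Z)-2,3,4,8-tetramethoxy-5,7-dioxooct-3-enoate, racemic, present as its magnesium diketonate | COCC(=O)CC(=O)/C(OC)=C(/OC)C(OC)C(=O)OC | intermediate
6 | 4,5,6-trimethoxy-2-(methoxyacetyl)cyclohex-4-ene-1,3-dione, transient keto tautomer of 7, stereocentres undefined | COCC(=O)C1C(=O)C(OC)=C(OC)C(OC)C1=O | intermediate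
7 | 1-(2,6-dihydroxy-3,4,5-trimethoxyphenyl)-2-methoxyethan-1-one | COCC(=O)c1c(O)c(OC)c(OC)c(OC)c1O | intermediate
8 | 3,5-dihydroxy-4-methoxybenzoic acid | COc1c(O)cc(C(=O)O)cc1O | starting material
9 | benzyl 3,5-bis(benzyloxy)-4-methoxybenzoate | COc1c(OCc2ccccc2)cc(C(=O)OCc2ccccc2)cc1OCc1ccccc1 | intermediate
10 | 3,5-bis(benzyloxy)-4-methoxybenzoic acid | COc1c(OCc2ccccc2)cc(C(=O)O)cc1OCc1ccccc1 | intermediate
11 | 3,5-bis(benzyloxy)-4-methoxybenzoic anhydride | COc1c(OCc2ccccc2)cc(C(=O)OC(=O)c2cc(OCc3ccccc3)c(OC)c(OCc3ccccc3)c2)cc1OCc1ccccc1 | intermediate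
12 | 2-[3,5-bis(benzyloxy)-4-methoxyphenyl]-3,6,7,8-tetramethoxy-4-oxo-4H-chromen-5-yl 3,5-bis(benzyloxy)-4-methoxybenzoate | COc1c(OCc2ccccc2)cc(-c2oc3c(OC)c(OC)c(OC)c(OC(=O)c4cc(OCc5ccccc5)c(OC)c(OCc5ccccc5)c4)c3c(=O)c2OC)cc1OCc1ccccc1 | intermediate
13 | 2-[3,5-bis(benzyloxy)-4-methoxyphenyl]-5-hydroxy-3,6,7,8-tetramethoxy-4H-chromen-4-one | COc1c(OCc2ccccc2)cc(-c2oc3c(OC)c(OC)c(OC)c(O)c3c(=O)c2OC)cc1OCc1ccccc1 | intermediate
14 | 5,3',5'-trihydroxy-3,6,7,8,4'-pentamethoxyflavone | COc1c(O)cc(-c2oc3c(OC)c(OC)c(OC)c(O)c3c(=O)c2OC)cc1O | target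

Total step count: 7. Longest linear sequence: 5 steps (steps 1, 2, 3, 6, 7); the ring B branch (steps 4 and 5) joins at step 6.

Steps most likely to fail

Step 3. The opening equilibrium may stay on the side of the closed pyranone, or of its unreactive side-chain dienolate, so that the chain never folds. The fallback sets out from 4 and comes back at 13.
- **Change of approach:** the ring is unmasked by hydrolysis instead of alcoholysis, and the C7 methyl group is placed at the flavone stage.
- **Opening:** Mg(OMe)2 in methanol containing a measured small excess of water lets hydroxide add next to the ring oxygen. The open form is then drained from the equilibrium as the doubly deprotonated methyl 2,4,8-trimethoxy-3,5,7-trioxooctanoate F1.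
- **Folding:** F1 should undergo the same C4a-to-C8a Claisen closure to 1-(2,4,6-trihydroxy-3,5-dimethoxyphenyl)-2-methoxyethan-1-one F2.
- **Annulation:** condensation of F2 with 11 under the conditions of step 6 would pass through 2-[3,5-bis(benzyloxy)-4-methoxyphenyl]-3,6,8-trimethoxy-4-oxo-4H-chromene-5,7-diyl bis[3,5-bis(benzyloxy)-4-methoxybenzoate] F3. After KOH it would give 2-[3,5-bis(benzyloxy)-4-methoxyphenyl]-5,7-dihydroxy-3,6,8-trimethoxy-4H-chromen-4-one F4, again a single isomer by symmetry.
- **Methylation:** Me2SO4 (1 equiv), K2CO3, acetone should methylate only the 7-OH, because the 5-OH is held in the hydrogen bond to C4=O. This delivers 13.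
- **Convergence and cost:** any 7 formed beside F2 converges on 13 as well. The price is exposure of the ester to hydroxide, which is why this is the second choice.

Step 1. The first-formed carbinol may ionise and capture a second kojic acid, or the aldehyde ester may oligomerise under amine catalysis faster than it is trapped. The fallback sets out from 1 and comes back at 4.
- **Change of approach:** the neutral aldehyde ester is replaced by glyoxylate anion in water, the hydroxyalkylation used for phenols on the way to mandelic acids.
- **Condensation:** kojic acid and aqueous glyoxylic acid with NaOH at about pH 10 and rt should give, after acidification, 2-hydroxy-2-[3-hydroxy-6-(hydroxymethyl)-4-oxo-4H-pyran-2-yl]acetic acid F5. Its carboxylate charge discourages a second condensation.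
- **Methylation:** MeI and Ag2O in DMF then methylate the acid together with the three hydroxyl groups and give 4 directly, so 2 and 3 are bypassed without extra steps.

Step 6. The electron-rich ketone may decompose thermally, or the O-to-C aroyl transfer may stall in the hot amine medium. The fallback sets out from 7 and 11 and comes back at 12. It is a stepwise Baker–Venkataraman sequence at low temperature.
- **Acylation:** 11 with DMAP in pyridine at rt gives 2-(methoxyacetyl)-4,5,6-trimethoxybenzene-1,3-diyl bis[3,5-bis(benzyloxy)-4-methoxybenzoate] F6.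
- **Acyl transfer:** LiN(SiMe3)2 in THF, −78 °C to rt, moves one aroyl group to the CH2(OMe) carbon. The product is 2-{3-[3,5-bis(benzyloxy)-4-methoxyphenyl]-2-methoxy-3-oxopropanoyl}-3-hydroxy-4,5,6-trimethoxyphenyl 3,5-bis(benzyloxy)-4-methoxybenzoate F7.
- **Ring closure:** NaOAc in AcOH at reflux closes ring C by cyclodehydration to 12, which the KOH treatment of step 6 converts into 13.

Further compounds
F1 | step 3 | methyl 2,4,8-trimethoxy-3,5,7-trioxooctanoate, mixture of stereoisomers and enol forms | COCC(=O)CC(=O)C(OC)C(=O)C(OC)C(=O)OC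
F2 | step 3 | 1-(2,4,6-trihydroxy-3,5-dimethoxyphenyl)-2-methoxyethan-1-one | COCC(=O)c1c(O)c(OC)c(O)c(OC)c1O
F3 | step 3 | 2-[3,5-bis(benzyloxy)-4-methoxyphenyl]-3,6,8-trimethoxy-4-oxo-4H-chromene-5,7-diyl bis[3,5-bis(benzyloxy)-4-methoxybenzoate] | COc1c(OCc2ccccc2)cc(-c2oc3c(OC)c(OC(=O)c4cc(OCc5ccccc5)c(OC)c(OCc5ccccc5)c4)c(OC)c(OC(=O)c4cc(OCc5ccccc5)c(OC)c(OCc5ccccc5)c4)c3c(=O)c2OC)cc1OCc1ccccc1
F4 | step 3 | 2-[3,5-bis(benzyloxy)-4-methoxyphenyl]-5,7-dihydroxy-3,6,8-trimethoxy-4H-chromen-4-one | COc1c(OCc2ccccc2)cc(-c2oc3c(OC)c(O)c(OC)c(O)c3c(=O)c2OC)cc1OCc1ccccc1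
F5 | step 1 | 2-hydroxy-2-[3-hydroxy-6-(hydroxymethyl)-4-oxo-4H-pyran-2-yl]acetic acid, racemic | OCc1cc(=O)c(O)c(C(O)C(=O)O)o1
F6 | step 6 | 2-(methoxyacetyl)-4,5,6-trimethoxybenzene-1,3-diyl bis[3,5-bis(benzyloxy)-4-methoxybenzoate] | COCC(=O)c1c(OC(=O)c2cc(OCc3ccccc3)c(OC)c(OCc3ccccc3)c2)c(OC)c(OC)c(OC)c1OC(=O)c1cc(OCc2ccccc2)c(OC)c(OCc2ccccc2)c1
F7 | step 6 | 2-{3-[3,5-bis(benzyloxy)-4-methoxyphenyl]-2-methoxy-3-oxopropanoyl}-3-hydroxy-4,5,6-trimethoxyphenyl 3,5-bis(benzyloxy)-4-methoxybenzoate, racemic | COC(C(=O)c1cc(OCc2ccccc2)c(OC)c(OCc2ccccc2)c1)C(=O)c1c(O)c(OC)c(OC)c(OC)c1OC(=O)c1cc(OCc2ccccc2)c(OC)c(OCc2ccccc2)c1
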